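**Retrosynthetic overview**
- The γ-lactone and the C6–Cl bond are made last by forming the C7–O bond: an anti chlorolactonisation of the (E)-C6=C7 alkene of a macrocyclic 3-hydroxy tert-butyl ester.
- The ten-membered ring is closed at C2–C3 by a Nozaki–Hiyama–Kishi reaction (dienyl iodide onto a neopentyl aldehyde).
- The C8/C17 centres come from a propionate aldol onto an (E)-trienone, itself made by Claisen–Schmidt condensation of a C8 methyl ketone with a 2-methylidene dienal.
- Ring A (C1, C9, C10) comes from a Cu-catalysed asymmetric conjugate addition / syn-aldol on 3-methylcyclohexenone; C13–O from enone β-borylation/oxidation; C11=CH2 by methylenation.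
- Ring order: six-membered ring A (present from the start), then the ten-membered ring, then the lactone.

Assumption: briarane numbering (C1–C20) is used for positions in all intermediates; TBS = tert-butyldimethylsilyl. The route is a proposal and has not been run.

**Step 1**
Reactants: 1 methyl 2,2-dimethoxypropanoate
Product: 2 2,2-dimethoxypropanal
Conditions: iBu2AlH (1.05 equiv), CH2Cl2, −78 °C; aq potassium sodium tartrate
Reagents that add atoms: none
Why: Low-temperature ester half-reduction stops at the aldehyde because the α,α-dialkoxy aluminium hemiacetal is stable until quench; no stereocentre.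

**Step 2**
Reactants: 3 3-methylcyclohex-2-en-1-one; 4 (chloromethyl)dimethyl(propan-2-yloxy)silane; 2 2,2-dimethoxypropanal
Product: 8 ketol (2S,3S)-2-[(1S)-1-hydroxy-2,2-dimethoxypropyl]-3-methyl-3-{[dimethyl(propan-2-yloxy)silyl]methyl}cyclohexan-1-one, via Grignard reagent 5 (not isolated), via magnesium enolate 6 (not isolated), via titanium enolate 7 (not isolated)
Conditions: 4, Mg, THF, 40 °C; then 3, Cu(OTf)2 (3 mol %), chiral 4,5-diphenylimidazolinium NHC precursor (4 mol %, enantiomer giving 1S), Et2O, −30 °C; ClTi(OiPr)3, −78 °C; 2, −78 °C; aq NH4Cl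
Reagents that add atoms: none
Why: Tandem copper–NHC-catalysed asymmetric conjugate addition / aldol: the catalyst sets the C1 quaternary centre, the enolate is attacked anti to the new bulky silylmethyl group (C10, C2/C9 trans), and the triisopropoxytitanium enolate gives the syn aldol (9S) by its geometry-independent syn selectivity.

**Step 3**
Reactants: 8 ketol
Product: 10 enone (5S,6S)-6-[(1S)-2,2-dimethoxy-1-(trimethylsilyloxy)propyl]-5-methyl-5-{[dimethyl(propan-2-yloxy)silyl]methyl}cyclohex-2-en-1-one, via bis-silylated enol ether 9 (not isolated)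
Conditions: LiN(iPr)2 (2.3 equiv), Me3SiCl (3 equiv), THF, −78 °C; then Pd(OAc)2 (10 mol %), O2 (1 atm), DMSO, 25 °C
Reagents that add atoms: chlorotrimethylsilane (C[Si](C)(C)Cl)
Why: Saegusa–Ito dehydrogenation: kinetic deprotonation is only possible at C12 (C10 is hindered and C1 is quaternary), the palladium-mediated dehydrosilylation gives the C12=C13 enone, and the C9 alkoxide is capped as its trimethylsilyl ether; no new stereocentre.

**Step 4**
Reactants: 10 enone
Product: 12 triol (2S,3S,5R)-5-hydroxy-2-[(1S)-1-hydroxy-2,2-dimethoxypropyl]-3-(hydroxymethyl)-3-methylcyclohexan-1-one, via boronate 11 (not isolated)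
Conditions: CuCl (5 mol %), NaOtBu (10 mol %), xantphos (5 mol %), B2pin2 (1.1 equiv), MeOH (2 equiv), THF, 0 °C; then 30 % H2O2, KF, KHCO3, THF/MeOH, 25 °C
Reagents that add atoms: hydrogen peroxide (OO)
Why: Copper-catalysed conjugate borylation adds Bpin to C13 anti to the axial C1 methyl (both side chains equatorial), and the one-pot peroxide step oxidises C–B with retention (13-OH trans to the methyl), performs the Tamao oxidation of the alkoxysilane to the C2 hydroxymethyl and removes the trimethylsilyl ether.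

**Step 5**
Reactants: 12 triol
Product: 13 tris(tert-butyldimethylsilyl) ether of triol 12 (O2/O9/O13 silylated)
Conditions: tBuMe2SiOTf (3.6 equiv), 2,6-lutidine, CH2Cl2, −78 to 0 °C
Reagents that add atoms: tert-butyldimethylsilyl triflate (CC(C)(C)[Si](C)(C)OS(=O)(=O)C(F)(F)F)
Why: Silyl triflate silylation protects all three hydroxyls, the hindered C9–OH included, before the basic steps; no stereochemical change.

**Step 6**
Reactants: 13 tris-silyl ketone
Product: 14 exocyclic alkene (C11=CH2 in place of the C11 ketone of 13)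
Conditions: Cp2TiMe2 (3 equiv), toluene, 65 °C, dark
Reagents that add atoms: dimethyltitanocene ([CH3-].[CH3-].[Ti+4].c1cc[cH-]c1.c1cc[cH-]c1)
Why: Petasis methylenation is non-basic, so the hindered β-silyloxy ketone is converted without β-elimination or C10 epimerisation, and the ketal and silyl ethers are inert.

**Step 7**
Reactants: 14 exocyclic alkene
Product: 15 methyl ketone (C8 dimethyl ketal of 14 hydrolysed to C8=O)
Conditions: LiBF4 (1 equiv), MeCN/H2O (50:1), 25 °C
Reagents that add atoms: water (O)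
Why: Mild Lewis-acid ketal hydrolysis unmasks the C8 methyl ketone while the silyl ethers and the exocyclic alkene survive.

**Step 8**
Reactants: 16 but-3-yn-1-ol
Product: 18 (E)-4-iodobut-3-en-1-ol, via vinylstannane 17 (not isolated)
Conditions: Bu3SnH (1.3 equiv), AIBN (5 mol %), 80 °C; then I2, CH2Cl2, 0 °C
Reagents that add atoms: iodine (II)
Why: Radical hydrostannation gives the thermodynamic (E)-1-stannylalkene and iododestannylation proceeds with retention, fixing what becomes the 3E alkene.

**Step 9**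
Reactants: 18 (E)-4-iodobut-3-en-1-ol
Product: 19 (E)-4-iodobut-3-enal
Conditions: Dess–Martin periodinane, NaHCO3, CH2Cl2, 0 °C
Reagents that add atoms: none
Why: Buffered Dess–Martin oxidation gives the β,γ-unsaturated aldehyde without double-bond migration; it is used crude.

**Step 10**
Reactants: 19 (E)-4-iodobut-3-enal
Product: 20 (E)-4-iodo-2-methylidenebut-3-enal
Conditions: 37 % aq CH2O, pyrrolidine (10 mol %), EtCO2H (10 mol %), iPrOH, 45 °C
Reagents that add atoms: formaldehyde (C=O)
Why: Amine-catalysed Mannich condensation/elimination (organocatalytic α-methylenation) installs the C16 methylidene and gives a non-enolisable 2-substituted acrolein.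

**Step 11**
Reactants: 15 methyl ketone; 20 (E)-4-iodo-2-methylidenebut-3-enal
Product: 24 (3E,6E)-trienone (side chain C9H(OTBS)–C8(=O)–CH=CH–C(=CH2)–CH=CH–I), via lithium enolate 21 (not isolated), via lithium aldolate 22 (not isolated), via mesylate 23 (not isolated)
Conditions: LiN(SiMe3)2 (1.1 equiv), THF, −78 °C; 20; then MeSO2Cl, Et3N, −78 to 0 °C
Reagents that add atoms: none
Why: Claisen–Schmidt sequence: the kinetic methyl-ketone enolate adds 1,2 to the non-enolisable enal, and mesylation/E1cB elimination gives the conjugated (E)-enone; C9 is not enolised at −78 °C.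

**Step 12**
Reactants: 24 trienone; 25 tert-butyl propanoate
Product: 27 tertiary alcohol (8R,17R) tert-butyl ester (aldol adduct at C8), via lithium ester enolate 26 (not isolated)
Conditions: 25, LiN(iPr)2, THF/DMPU (4:1), −78 °C; then 24, −78 °C, 20 min; AcOH quench at −78 °C
Reagents that add atoms: none
Why: Ester-enolate aldol addition at −78 °C is 1,2-selective; polar Felkin–Anh attack anti to the C9 silyloxy group sets C8, and the closed transition state of the enolate with methyl cis to OLi (C9 branch equatorial) sets C17, which is also the thermodynamically preferred α-epimer.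

**Step 13**
Reactants: 27 tertiary alcohol
Product: 28 primary alcohol (C2–OH free; O9/O13 silyl ethers kept)
Conditions: HF·pyridine, pyridine, THF, 0 °C
Reagents that add atoms: none
Why: Buffered HF·pyridine cleaves the primary silyl ether much faster than the two secondary ones.

**Step 14**
Reactants: 28 primary alcohol
Product: 29 aldehyde (C2=O)
Conditions: Dess–Martin periodinane, NaHCO3, CH2Cl2, 0 °C
Reagents that add atoms: none
Why: Dess–Martin oxidation gives the non-enolisable neopentyl aldehyde; the tertiary C8 alcohol is inert.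

**Step 15**
Reactants: 29 aldehyde
Product: 30 macrocyclic diol (ten-membered ring; 2S-OH; 8-OH; O9/O13 silyl ethers; tert-butyl ester)
Conditions: CrCl2 (10 equiv), NiCl2 (2 mol %), DMSO/THF (3:1), 0.002 M, 25 °C
Reagents that add atoms: none
Why: Nozaki–Hiyama–Kishi reaction: nickel-catalysed formation of the alkenylchromium species from the (E)-dienyl iodide and its chemoselective addition to the aldehyde at high dilution closes the ring with retention of the 3E geometry, and addition to the aldehyde conformer with C=O turned away from ring A is expected to give the 2S carbinol.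

**Step 16**
Reactants: 30 macrocyclic diol
Product: 31 tetraol tert-butyl ester (2-OH/8-OH/9-OH/13-OH)
Conditions: HF·pyridine (excess), THF, 25 °C
Reagents that add atoms: none
Why: Fluoride cleaves both secondary silyl ethers, while the tert-butyl ester survives and prevents lactonisation onto O9.

**Step 17**
Reactants: 31 tetraol
Product: 32 2,9,13-triacetate tert-butyl ester (8-OH free)
Conditions: Ac2O, pyridine, DMAP (cat.), CH2Cl2, 0 to 25 °C
Reagents that add atoms: acetic anhydride (CC(=O)OC(C)=O)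
Why: Acylation of the three secondary alcohols; the tertiary C8 hydroxyl does not react under these conditions.

**Step 18**
Reactants: 32 triacetate tert-butyl ester
Product: 33 CNP0268873.1 (target)
Conditions: 1,3-dichloro-5,5-dimethylhydantoin (0.6 equiv), cinchona amino-thiocarbamate catalyst (10 mol %), CHCl3/toluene (1:1), 4 Å MS, −40 °C
Reagents that add atoms: 1,3-dichloro-5,5-dimethylhydantoin (CC1(C)N(Cl)C(=O)N(Cl)C1=O)
Why: Proposed new method: a hydroxyl-anchored, Lewis-base-catalysed 1,2-anti-chlorolactonisation with the tert-butyl ester as nucleophile, in which the thiocarbamate sulfur takes Cl+ from the hydantoin, the protonated quinuclidine hydrogen-bonds to the C8 hydroxyl and so delivers chlorine only to the adjacent C6=C7 bond, the ester carbonyl oxygen attacks C7 5-exo and anti to chlorine in a concerted nucleophile-assisted addition that outruns relaxation to a dienyl cation (the cross-conjugated diene is twisted in the ring), and the tert-butyl oxocarbenium ion loses 2-methylpropene; anti addition to the E alkene gives 6S,7R and closure through the hydroxyl-inside conformer gives the trans-fused lactone with 8-OH cis to C6; the closest known reactions are amino-thiocarbamate/cinchona-catalysed halolactonisations of 1,2-disubstituted 4-alkenoic acids, halolactonisation of tert-butyl esters and hydroxyl-directed iodolactonisation of 3-hydroxy-4-alkenoic acids, none shown for chlorine on an alkene inside a cross-conjugated triene.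

**Compound list**
1 | methyl 2,2-dimethoxypropanoate | COC(=O)C(C)(OC)OC | starting material
2 | 2,2-dimethoxypropanal | CC(OC)(OC)C=O | intermediate
3 | 3-methylcyclohex-2-en-1-one | CC1=CC(=O)CCC1 | starting material
4 | (chloromethyl)dimethyl(propan-2-yloxy)silane | CC(C)O[Si](C)(C)CCl | starting material
5 | {[dimethyl(propan-2-yloxy)silyl]methyl}magnesium chloride | CC(C)O[Si](C)(C)C[Mg]Cl | intermediate
6 | chloromagnesium (3S)-3-methyl-3-{[dimethyl(propan-2-yloxy)silyl]methyl}cyclohex-1-en-1-olate | Cl[Mg]OC1=C[C@@](C)(C[Si](C)(C)OC(C)C)CCC1 | intermediate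
7 | tri(propan-2-yloxy)titanium (3S)-3-methyl-3-{[dimethyl(propan-2-yloxy)silyl]methyl}cyclohex-1-en-1-olate | CC(C)O[Ti](OC(C)C)(OC(C)C)OC1=C[C@@](C)(C[Si](C)(C)OC(C)C)CCC1 | intermediate
8 | (2S,3S)-2-[(1S)-1-hydroxy-2,2-dimethoxypropyl]-3-methyl-3-{[dimethyl(propan-2-yloxy)silyl]methyl}cyclohexan-1-one | O=C1CCC[C@](C)(C[Si](C)(C)OC(C)C)[C@H]1[C@H](O)C(C)(OC)OC | intermediate
9 | trimethylsilyl enol ether (C11=C12) of 8 with O9 as trimethylsilyl ether | C[Si](C)(C)OC1=CCC[C@](C)(C[Si](C)(C)OC(C)C)[C@H]1[C@H](O[Si](C)(C)C)C(C)(OC)OC | intermediate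
10 | (5S,6S)-6-[(1S)-2,2-dimethoxy-1-(trimethylsilyloxy)propyl]-5-methyl-5-{[dimethyl(propan-2-yloxy)silyl]methyl}cyclohex-2-en-1-one | O=C1C=CC[C@](C)(C[Si](C)(C)OC(C)C)[C@H]1[C@H](O[Si](C)(C)C)C(C)(OC)OC | intermediate
11 | 13-(pinacolboryl) ketone: 10 with C12–C13 saturated and Bpin on C13 trans to the C1 methyl | O=C1C[C@H](B2OC(C)(C)C(C)(C)O2)C[C@](C)(C[Si](C)(C)OC(C)C)[C@H]1[C@H](O[Si](C)(C)C)C(C)(OC)OC | intermediate
12 | (2S,3S,5R)-5-hydroxy-2-[(1S)-1-hydroxy-2,2-dimethoxypropyl]-3-(hydroxymethyl)-3-methylcyclohexan-1-one | O=C1C[C@H](O)C[C@](C)(CO)[C@H]1[C@H](O)C(C)(OC)OC | intermediate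
13 | (2S,3S,5R)-5-(TBS-oxy)-2-[(1S)-1-(TBS-oxy)-2,2-dimethoxypropyl]-3-[(TBS-oxy)methyl]-3-methylcyclohexan-1-one | O=C1C[C@H](O[Si](C)(C)C(C)(C)C)C[C@](C)(CO[Si](C)(C)C(C)(C)C)[C@H]1[C@H](O[Si](C)(C)C(C)(C)C)C(C)(OC)OC | intermediate
14 | methylidene analogue of 13 (C11=CH2; 1S,9S,10S,13S) | C=C1C[C@H](O[Si](C)(C)C(C)(C)C)C[C@](C)(CO[Si](C)(C)C(C)(C)C)[C@H]1[C@H](O[Si](C)(C)C(C)(C)C)C(C)(OC)OC | intermediate
15 | methyl ketone: 14 with the C8 ketal hydrolysed (side chain CH(OTBS)–CO–CH3) | C=C1C[C@H](O[Si](C)(C)C(C)(C)C)C[C@](C)(CO[Si](C)(C)C(C)(C)C)[C@H]1[C@H](O[Si](C)(C)C(C)(C)C)C(C)=O | intermediate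
16 | but-3-yn-1-ol | C#CCCO | starting material
17 | (E)-4-(tributylstannyl)but-3-en-1-ol | OCC/C=C/[Sn](CCCC)(CCCC)CCCC | intermediate
18 | (E)-4-iodobut-3-en-1-ol | OCC/C=C/I | intermediate
19 | (E)-4-iodobut-3-enal | O=CC/C=C/I | intermediate
20 | (E)-4-iodo-2-methylidenebut-3-enal | C=C(C=O)/C=C/I | intermediate
21 | lithium enolate of 15 (C7=C8–OLi) | C=C1C[C@H](O[Si](C)(C)C(C)(C)C)C[C@](C)(CO[Si](C)(C)C(C)(C)C)[C@H]1[C@H](O[Si](C)(C)C(C)(C)C)C(=C)O[Li] | intermediate
22 | lithium aldolate from 21 and 20 (C6–OLi, both C6 epimers) | C=C1C[C@H](O[Si](C)(C)C(C)(C)C)C[C@](C)(CO[Si](C)(C)C(C)(C)C)[C@H]1[C@H](O[Si](C)(C)C(C)(C)C)C(=O)CC(O[Li])C(=C)/C=C/I | intermediate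
23 | C6 methanesulfonate of the aldol adduct | C=C1C[C@H](O[Si](C)(C)C(C)(C)C)C[C@](C)(CO[Si](C)(C)C(C)(C)C)[C@H]1[C@H](O[Si](C)(C)C(C)(C)C)C(=O)CC(OS(C)(=O)=O)C(=C)/C=C/I | intermediate
24 | (3E,6E)-trienone: C9H(OTBS)–C8(=O)–CH=CH–C(=CH2)–CH=CH–I on the ring of 14 | C=C1C[C@H](O[Si](C)(C)C(C)(C)C)C[C@](C)(CO[Si](C)(C)C(C)(C)C)[C@H]1[C@H](O[Si](C)(C)C(C)(C)C)C(=O)/C=C/C(=C)/C=C/I | intermediate
25 | tert-butyl propanoate | CCC(=O)OC(C)(C)C | starting material
26 | lithium enolate of tert-butyl propanoate (methyl cis to OLi) | C/C=C(\O[Li])OC(C)(C)C | intermediate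
27 | (8R,17R) aldol adduct: 24 with C8(OH)[CH(CH3)CO2tBu] in place of the C8 ketone | C=C1C[C@H](O[Si](C)(C)C(C)(C)C)C[C@](C)(CO[Si](C)(C)C(C)(C)C)[C@H]1[C@H](O[Si](C)(C)C(C)(C)C)[C@](O)([C@@H](C)C(=O)OC(C)(C)C)/C=C/C(=C)/C=C/I | intermediate
28 | primary alcohol: 27 with C2–OH free | C=C1C[C@H](O[Si](C)(C)C(C)(C)C)C[C@](C)(CO)[C@H]1[C@H](O[Si](C)(C)C(C)(C)C)[C@](O)([C@@H](C)C(=O)OC(C)(C)C)/C=C/C(=C)/C=C/I | intermediate
29 | aldehyde: 28 oxidised at C2 | C=C1C[C@H](O[Si](C)(C)C(C)(C)C)C[C@](C)(C=O)[C@H]1[C@H](O[Si](C)(C)C(C)(C)C)[C@](O)([C@@H](C)C(=O)OC(C)(C)C)/C=C/C(=C)/C=C/I | intermediate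
30 | macrocyclic diol (1S,2S,8R,9S,10S,13S,17R; 3E,6E; 2-OH, 8-OH; 9,13-bis-TBS ethers; tert-butyl ester) | C=C1C[C@H](O[Si](C)(C)C(C)(C)C)C[C@]2(C)[C@@H](O)/C=C/C(=C)/C=C/[C@@](O)([C@@H](C)C(=O)OC(C)(C)C)[C@@H](O[Si](C)(C)C(C)(C)C)[C@@H]12 | intermediate
31 | macrocyclic 2,8,9,13-tetraol tert-butyl ester | C=C1C[C@H](O)C[C@]2(C)[C@@H](O)/C=C/C(=C)/C=C/[C@@](O)([C@@H](C)C(=O)OC(C)(C)C)[C@@H](O)[C@@H]12 | intermediate
32 | macrocyclic 2,9,13-triacetate tert-butyl ester (8-OH free) | C=C1C[C@H](OC(C)=O)C[C@]2(C)[C@@H](OC(C)=O)/C=C/C(=C)/C=C/[C@@](O)([C@@H](C)C(=O)OC(C)(C)C)[C@@H](OC(C)=O)[C@@H]12 | intermediate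
33 | CNP0268873.1 (1S,2S,6S,7R,8R,9S,10S,13S,17R; 3E) | C=C1C[C@H](OC(C)=O)C[C@]2(C)[C@@H](OC(C)=O)/C=C/C(=C)[C@H](Cl)[C@@H]3OC(=O)[C@H](C)[C@@]3(O)[C@@H](OC(C)=O)[C@@H]12 | target

**Step count and risks**
Total steps: 18. Longest linear sequence: 15 (steps 1, 2–7, 11–18).

The three steps most likely to fail:

Step 18 (the new chlorolactonisation) may give 1,4-adducts, the six-membered lactone, or chlorination of the methylidene groups. The fallback uses known chemistry and sets out from 32. VO(acac)2/tBuOOH in CH2Cl2 epoxidises only the C6=C7 bond next to the C8 hydroxyl and gives the trans-epoxy alcohol F1. ClTi(OiPr)3 then opens the epoxide at the allylic C6 with inversion (the usual C3 opening of a 2,3-epoxy alcohol) to give the chlorohydrin F2. CF3CO2H removes the tert-butyl group and the 7-hydroxy acid lactonises, returning to 33.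

Step 15 (closure of a ten-membered ring holding two E alkenes) may not cyclise. The fallback sets out from 28 and replaces the chromium chemistry by a rhodium-catalysed alkenylboron addition. Miyaura borylation (PdCl2(dppf), B2pin2, KOAc, DMSO) converts the iodide into the dienyl boronate F3. Dess–Martin oxidation gives the boronate aldehyde F4. [Rh(OH)(cod)]2 in aqueous dioxane at high dilution adds the alkenylrhodium species to the aldehyde and comes back to the route at 30.

Step 2 (one-pot conjugate addition / titanium aldol) may give low syn selectivity or yield. The fallback splits it, setting out from 3 and 4. The copper-catalysed conjugate addition is quenched with Me3SiCl to give the isolated silyl enol ether F5. A chelation-controlled Mukaiyama aldol with 2 (MgBr2·OEt2, CH2Cl2, −78 °C, open transition state, syn-selective) and acidic work-up then returns to the route at 8.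

**Further compounds**
F1 | step 18 | 6,7-trans-epoxy alcohol of 32 | C=C1C[C@H](OC(C)=O)C[C@]2(C)[C@@H](OC(C)=O)/C=C/C(=C)[C@H]3O[C@@H]3[C@@](O)([C@@H](C)C(=O)OC(C)(C)C)[C@@H](OC(C)=O)[C@@H]12
F2 | step 18 | (6S,7R)-6-chloro-7-hydroxy tert-butyl ester | C=C1C[C@H](OC(C)=O)C[C@]2(C)[C@@H](OC(C)=O)/C=C/C(=C)[C@H](Cl)[C@H](O)[C@@](O)([C@@H](C)C(=O)OC(C)(C)C)[C@@H](OC(C)=O)[C@@H]12
F3 | step 15 | dienyl pinacol boronate alcohol (28 with Bpin in place of iodine) | C=C1C[C@H](O[Si](C)(C)C(C)(C)C)C[C@](C)(CO)[C@H]1[C@H](O[Si](C)(C)C(C)(C)C)[C@](O)([C@@H](C)C(=O)OC(C)(C)C)/C=C/C(=C)/C=C/B1OC(C)(C)C(C)(C)O1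
F4 | step 15 | dienyl pinacol boronate aldehyde (29 with Bpin in place of iodine) | C=C1C[C@H](O[Si](C)(C)C(C)(C)C)C[C@](C)(C=O)[C@H]1[C@H](O[Si](C)(C)C(C)(C)C)[C@](O)([C@@H](C)C(=O)OC(C)(C)C)/C=C/C(=C)/C=C/B1OC(C)(C)C(C)(C)O1
F5 | step 2 | (3S)-3-methyl-3-{[dimethyl(propan-2-yloxy)silyl]methyl}-1-(trimethylsilyloxy)cyclohex-1-ene | C[Si](C)(C)OC1=C[C@@](C)(C[Si](C)(C)OC(C)C)CCC1
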